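## Retrosynthetic overview

1. Positions are named with labdane numbering: ring A = C1–C5/C10, ring B = C5–C10, C19 = CO2H and C18 = CH3 on C4, C20 = CH3 on C10, C17 = exocyclic CH2 on C8, side chain C11–C15 on C9. The C8=CH2 group is cut back to a C8 ketone (methylenation) and the C6–C7 single bond to an enone (hydrogenation).
2. The C6=C7–C8=O enone and the free C19 acid both come from a tricyclic silyl enol ether in which C19 is tied to C6 as a γ-lactone. Fluoride-induced β-elimination opens this temporary ring, so the tether leaves no trace and the C15 methyl ester is never touched.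
3. Ring B is cut at C5–C6 and C9–C10: intramolecular Diels–Alder reaction of a 1-acyloxy-3-silyloxy diene (C6=C7–C8(OSi)=C9, side chain on C9) whose acyl group is the ring-A acid. Ring order: ring A first (bought as a cyclohexenone, C4 set by catalysis), then ring B and the temporary lactone together, then the lactone is opened.
4. The triene is cut at the C6–O bond into (S)-1,3-dimethylcyclohex-2-ene-1-carboxylic acid and a terminal ynone (amine-catalysed acid addition, then silyl enol ether). The ynone comes from methyl hydrogen (R)-3-methylglutarate, which supplies C13.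
5. Enabling feature: the A/B fusion is cis and the C4 carboxyl is on the same face of ring A as both ring-B bonds (C5–C6 and C10–C9), while C19, C6 and C8 are 1,3-related. C19 can therefore serve as a three-atom tether to C6 that forces the diene onto the correct face of the C5=C10 alkene and is later expelled by the C8 carbonyl.

Key step: step 9

Remark on the structure: the stereodescriptors of the target define a cis-fused decalin, (4S,5R,9R,10S,13R) in labdane numbering, with H-5, CH3-20 and the C9 side chain on one face and the C4 carboxyl on the other; the route is planned for exactly this isomer.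

## Route

Step 1
Reactants: 1 methyl 3-oxocyclohex-1-ene-1-carboxylate
Product: 3 methyl (S)-1-methyl-3-(trifluoromethylsulfonyloxy)cyclohex-2-ene-1-carboxylate, via methylzinc enolate 2 (not isolated)
Conditions: Me2Zn (3 equiv), (CuOTf)2·C6H6 (2.5 mol%), chiral sulfonate-bearing NHC·Ag(I) complex (2.5 mol%, the enantiomer that delivers the (S) centre), t-BuOMe, −30 °C; then Tf2O (1.5 equiv), −78 → 0 °C
Reagents that add atoms: dimethylzinc, C[Zn]C; trifluoromethanesulfonic anhydride, O=S(=O)(OS(=O)(=O)C(F)(F)F)C(F)(F)F
Why: Copper–NHC-catalysed asymmetric conjugate addition of Me2Zn to a β-(alkoxycarbonyl) cyclohexenone should build the quaternary C4 centre under catalyst control, and O-triflation of the regiodefined zinc enolate fixes the position of the future C5=C10 double bond.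

Step 2
Reactants: 3 methyl (S)-1-methyl-3-(trifluoromethylsulfonyloxy)cyclohex-2-ene-1-carboxylate
Product: 4 methyl (S)-1,3-dimethylcyclohex-2-ene-1-carboxylate
Conditions: MeMgBr (1.5 equiv), Fe(acac)3 (5 mol%), THF/NMP, −30 °C
Reagents that add atoms: methylmagnesium bromide, C[Mg]Br
Why: Iron-catalysed Kumada-type cross-coupling of an alkenyl triflate with MeMgBr should replace OTf by the C20 methyl at a temperature at which the methyl ester is not attacked; no stereocentre is involved.

Step 3
Reactants: 4 methyl (S)-1,3-dimethylcyclohex-2-ene-1-carboxylate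
Product: 5 (S)-1,3-dimethylcyclohex-2-ene-1-carboxylic acid
Conditions: LiOH·H2O (5 equiv), THF/MeOH/H2O, 60 °C; then cold 1 M HCl to pH 3
Reagents that add atoms: lithium hydroxide, [Li+].[OH-]
Why: Saponification of the hindered tertiary ester cannot epimerise the quaternary centre, and cold, mild acidification avoids acid-induced lactonisation of the β,γ-unsaturated acid.

Step 4
Reactants: 6 methyl hydrogen (R)-3-methylglutarate
Product: 7 1-(1,3-dioxoisoindolin-2-yl) 5-methyl (S)-3-methylpentanedioate
Conditions: N-hydroxyphthalimide, N,N'-diisopropylcarbodiimide, DMAP (5 mol%), CH2Cl2, 0 °C → rt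
Reagents that add atoms: N-hydroxyphthalimide, O=C1c2ccccc2C(=O)N1O
Why: Carbodiimide esterification gives the redox-active N-acyloxyphthalimide without touching the bought C13 stereocentre (the descriptor changes to S only through the priority rules).

Step 5
Reactants: 7 1-(1,3-dioxoisoindolin-2-yl) 5-methyl (S)-3-methylpentanedioate; 8 N-methoxy-N-methylacrylamide
Product: 9 methyl (R)-7-[methoxy(methyl)amino]-3-methyl-7-oxoheptanoate
Conditions: Ru(bpy)3(PF6)2 (1 mol%), Hantzsch ester (1.5 equiv), CH2Cl2, blue LEDs, rt
Reagents that add atoms: none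
Why: Photoredox decarboxylative Giese reaction: single-electron reduction of the phthalimide ester should release CO2 and a primary alkyl radical that adds to the acrylamide, the adduct radical being reduced by the dihydropyridine; the stereocentre β to the radical is not affected.

Step 6
Reactants: 9 methyl (R)-7-[methoxy(methyl)amino]-3-methyl-7-oxoheptanoate
Product: 11 methyl (R)-3-methyl-7-oxonon-8-ynoate, via magnesium hemiaminal 10 (not isolated)
Conditions: HC≡CMgBr (2.5 equiv), THF, −20 → 0 °C; inverse quench into cold 1 M HCl
Reagents that add atoms: ethynylmagnesium bromide, C#C[Mg]Br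
Why: Weinreb ketone synthesis: the chelated adduct 10 blocks over-addition, the alkynyl Grignard reagent is too unreactive towards the methyl ester at 0 °C, and the acidic inverse quench keeps the liberated amine from adding to the ynone.

Step 7
Reactants: 5 (S)-1,3-dimethylcyclohex-2-ene-1-carboxylic acid; 11 methyl (R)-3-methyl-7-oxonon-8-ynoate
Product: 12 methyl (3R,8E)-9-{[(1S)-1,3-dimethylcyclohex-2-ene-1-carbonyl]oxy}-3-methyl-7-oxonon-8-enoate
Conditions: DABCO (10 mol%), CH2Cl2, 0 °C → rt
Reagents that add atoms: none
Why: Tertiary-amine-catalysed conjugate addition (oxa-Michael) of a carboxylic acid to a terminal ynone is known to give (E)-β-acyloxy enones, and it joins the two fragments through the future tether without any activation of the hindered acid.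

Step 8
Reactants: 12 methyl (3R,8E)-9-{[(1S)-1,3-dimethylcyclohex-2-ene-1-carbonyl]oxy}-3-methyl-7-oxonon-8-enoate
Product: 13 methyl (3R,6Z,8E)-7-[(tert-butyldimethylsilyl)oxy]-9-{[(1S)-1,3-dimethylcyclohex-2-ene-1-carbonyl]oxy}-3-methylnona-6,8-dienoate
Conditions: TBSOTf (1.3 equiv), i-Pr2NEt (2 equiv), CH2Cl2, −78 → 0 °C
Reagents that add atoms: tert-butyldimethylsilyl trifluoromethanesulfonate, CC(C)(C)[Si](C)(C)OS(=O)(=O)C(F)(F)F
Why: Soft enolisation (silyl triflate/hindered amine) of the ketone at its only α-CH2 should give the Danishefsky-type 1-acyloxy-3-silyloxy diene, expected as the (Z)-enol ether (chain cis to OSi); the ester is not enolised and the non-nucleophilic base does not displace the vinylogous acyloxy group.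

Step 9
Reactants: 13 methyl (3R,6Z,8E)-7-[(tert-butyldimethylsilyl)oxy]-9-{[(1S)-1,3-dimethylcyclohex-2-ene-1-carbonyl]oxy}-3-methylnona-6,8-dienoate
Product: 14 tricyclic silyl enol ether lactone (cis-fused rings A/B, C7=C8–OTBS, C19(=O)–O–C6 γ-lactone)
Conditions: o-dichlorobenzene (5 mM), BHT (10 mol%), base-washed sealed tube, 200 °C
Reagents that add atoms: none
Why: Thermal type-1 intramolecular Diels–Alder reaction: the (1E,3Z)-1-acyloxy-3-silyloxy diene adds suprafacially across the trisubstituted C5=C10 alkene of ring A in a concerted, asynchronous [4+2] transition state; the closest known reaction type is the thermal cyclisation of ester-tethered nona-1,3,8-trienes with unactivated dienophiles, here helped by the quaternary C4 (gem-disubstituent effect), high dilution and about 200 °C. Ring B closes as the six-membered cycloadduct ring with both new σ-bonds on one face of ring A (hence the cis A/B fusion, H-5 and CH3-20 syn), and the C4–C19(=O)–O–C6 tether closes at the same time as a five-membered lactone. C5 and C10 are controlled by C4: the three-atom tether can deliver the diene only to the ring-A face that carries C19, so both ring-B bonds end syn to the carboxyl and anti to the C4 methyl, as in the target. C9 is controlled by diene geometry and transition-state mode: the (Z)-silyl enol ether holds the side chain "outside", and in the arrangement expected to be favoured, with ring A exo (only H-5 and CH3-20 lie under the diene, the quaternary C4 is anti to C7 about the forming C5–C6 bond), the side chain ends cis to CH3-20; C6 is a temporary centre that is lost in step 10. The step needs regio-, face- and exo-selectivity: the first two are enforced by the tether, the third rests on the steric bias just described, and the diene has no cis-allylic C–H that could divert it by a 1,5-hydrogen shift.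

Step 10
Reactants: 14 tricyclic silyl enol ether lactone
Product: 16 enone acid (8-oxo-17-norlabd-6-ene-15,19-dioic acid 15-methyl ester with the cis-fused skeleton of the target), via ammonium enolate 15 (not isolated)
Conditions: TBAF (1.1 equiv), AcOH (1.1 equiv), THF, 0 °C; crude product used directly
Reagents that add atoms: none
Why: Fluoride cleaves the silyl enol ether and enolate 15 expels the β-carboxylate (E1cB, the usual unveiling of an enone from a 1-oxy-3-silyloxy diene adduct, here aided by release of the strained lactone), which frees the C19 acid without any reagent that could touch the methyl ester; the acetic acid buffer protects C9.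

Step 11
Reactants: 16 enone acid
Product: 17 keto acid (8-oxo-17-norlabdane-15,19-dioic acid 15-methyl ester, cis-fused)
Conditions: H2 (1 atm), 10% Pd/C, EtOAc, rt
Reagents that add atoms: none
Why: Heterogeneous hydrogenation should saturate the conjugated C6=C7 bond, the only C=C present, under neutral conditions; no stereocentre is created or put at risk.

Step 12
Reactants: 17 keto acid
Product: 18 (1S,4aS,5R,8aR)-5-[(3R)-5-methoxy-3-methyl-5-oxopentyl]-1,4a-dimethyl-6-methylidenedecahydronaphthalene-1-carboxylic acid (target)
Conditions: Ph3PCH3Br (4 equiv), KOt-Bu (3.8 equiv), THF, 0 °C → rt; aqueous citric acid work-up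
Reagents that add atoms: methyltriphenylphosphonium bromide, C[P+](c1ccccc1)(c1ccccc1)c1ccccc1.[Br-]
Why: Wittig methylenation of the C8 ketone, as commonly used on 8-oxolabdanes, should tolerate the carboxylate and the methyl ester at room temperature, and C9 carries its side chain equatorial, which is also expected to be the more stable arrangement.

## Compound list

1 | methyl 3-oxocyclohex-1-ene-1-carboxylate | COC(=O)C1=CC(=O)CCC1 | starting material
2 | methylzinc enolate of methyl (S)-1-methyl-3-oxocyclohexane-1-carboxylate (not isolated) | C[Zn]OC1=C[C@@](C)(C(=O)OC)CCC1 | intermediate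
3 | methyl (S)-1-methyl-3-(trifluoromethylsulfonyloxy)cyclohex-2-ene-1-carboxylate | O=S(=O)(OC1=C[C@@](C)(C(=O)OC)CCC1)C(F)(F)F | intermediate
4 | methyl (S)-1,3-dimethylcyclohex-2-ene-1-carboxylate | CC1=C[C@@](C)(C(=O)OC)CCC1 | intermediate
5 | (S)-1,3-dimethylcyclohex-2-ene-1-carboxylic acid | CC1=C[C@@](C)(C(=O)O)CCC1 | intermediate
6 | methyl hydrogen (R)-3-methylglutarate [(R)-5-methoxy-3-methyl-5-oxopentanoic acid] | OC(=O)C[C@@H](C)CC(=O)OC | starting material
7 | 1-(1,3-dioxoisoindolin-2-yl) 5-methyl (S)-3-methylpentanedioate | O=C(C[C@@H](C)CC(=O)OC)ON1C(=O)c2ccccc2C1=O | intermediate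
8 | N-methoxy-N-methylacrylamide | C=CC(=O)N(C)OC | starting material
9 | methyl (R)-7-[methoxy(methyl)amino]-3-methyl-7-oxoheptanoate | CON(C)C(=O)CCC[C@@H](C)CC(=O)OC | intermediate
10 | bromomagnesium alkoxide of the tetrahedral ethynyl adduct of 9 (not isolated; new carbinol centre undefined) | C#CC(O[Mg]Br)(N(C)OC)CCC[C@@H](C)CC(=O)OC | intermediate
11 | methyl (R)-3-methyl-7-oxonon-8-ynoate | C#CC(=O)CCC[C@@H](C)CC(=O)OC | intermediate
12 | methyl (3R,8E)-9-{[(1S)-1,3-dimethylcyclohex-2-ene-1-carbonyl]oxy}-3-methyl-7-oxonon-8-enoate | CC1=C[C@@](C)(C(=O)O/C=C/C(=O)CCC[C@@H](C)CC(=O)OC)CCC1 | intermediate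
13 | methyl (3R,6Z,8E)-7-[(tert-butyldimethylsilyl)oxy]-9-{[(1S)-1,3-dimethylcyclohex-2-ene-1-carbonyl]oxy}-3-methylnona-6,8-dienoate | CC1=C[C@@](C)(C(=O)O/C=C/C(O[Si](C)(C)C(C)(C)C)=C/CC[C@@H](C)CC(=O)OC)CCC1 | intermediate
14 | Diels–Alder adduct: cis-fused decalin with C7=C8–OTBS enol ether and C19(=O)–O–C6 γ-lactone; H-5, CH3-20, the C6–O bond and the C9 side chain on one face of ring B; C4 and C13 as in 18 | CC(C)(C)[Si](C)(C)OC1=C[C@@H]2OC(=O)[C@@]3(C)CCC[C@](C)([C@@H]23)[C@@H]1CC[C@@H](C)CC(=O)OC | intermediate
15 | tetrabutylammonium enolate formed from 14 by desilylation (not isolated) | [O-]C1=C[C@@H]2OC(=O)[C@@]3(C)CCC[C@](C)([C@@H]23)[C@@H]1CC[C@@H](C)CC(=O)OC.CCCC[N+](CCCC)(CCCC)CCCC | intermediate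
16 | enone acid: 8-oxo-17-norlabd-6-ene-15,19-dioic acid 15-methyl ester, cis-fused, all stereocentres arranged as in 18 | O=C1C=C[C@@H]2[C@@](C)(CCC[C@]2(C)C(=O)O)[C@@H]1CC[C@@H](C)CC(=O)OC | intermediate
17 | keto acid: 8-oxo-17-norlabdane-15,19-dioic acid 15-methyl ester, cis-fused, all stereocentres arranged as in 18 | O=C1CC[C@@H]2[C@@](C)(CCC[C@]2(C)C(=O)O)[C@@H]1CC[C@@H](C)CC(=O)OC | intermediate
18 | (1S,4aS,5R,8aR)-5-[(3R)-5-methoxy-3-methyl-5-oxopentyl]-1,4a-dimethyl-6-methylidenedecahydronaphthalene-1-carboxylic acid (CNP0260608.1) | C=C1CC[C@@H]2[C@@](C)(CCC[C@]2(C)C(=O)O)[C@@H]1CC[C@@H](C)CC(=O)OC | target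

## Step count and risks

Total step count: 12. Longest linear sequence: 9 steps (steps 1–3 or 4–6, then 7–12).

Steps most likely to fail:

Step 9. What may go wrong: the unactivated, trisubstituted ring-A alkene may cyclo-add so slowly that the silyloxy diene degrades first, or the cycloaddition may run through the ring-A-endo mode and leave C9 epimeric. Fallback (sets out from 9 and 5, comes back at 16): the same two bonds are made photochemically in a de Mayo sequence. Weinreb amide 9 is reduced with Cp2Zr(H)Cl (THF, rt), which spares the ester, to methyl (R)-3-methyl-7-oxoheptanoate F1. Its pyrrolidine enamine is C-acetylated (AcCl, Et3N, then aqueous AcOH) to methyl (3R)-6-formyl-3-methyl-7-oxooctanoate F2 (enolised; the new centre is not defined). Acid 5 is converted with 1-chloro-N,N,2-trimethylprop-1-en-1-amine into (S)-1,3-dimethylcyclohex-2-ene-1-carbonyl chloride F3, which O-acylates the hydroxymethylene enol of F2 (Et3N, CH2Cl2, 0 °C) to the β-acyloxy enone methyl (3R)-6-acetyl-7-{[(1S)-1,3-dimethylcyclohex-2-ene-1-carbonyl]oxy}-3-methylhept-6-enoate F4 (E/Z mixture). Irradiation (350 nm, MeCN, 5 mM) should give the cyclobutane photoadduct F5 by intramolecular enone–alkene [2+2] cycloaddition, the five-membered lactone ring closing first; the C5–C6 and C9–C10 bonds are then in place on the carboxyl face of ring A. Aqueous KOH (MeOH/H2O, 40 °C) opens the lactone, the cyclobutanolate cleaves the C6–C9 bond by retro-aldol reaction, and the keto aldehyde closes by aldol condensation of the methyl ketone to the enone diacid F6. C9 is set by equilibration here, and C5, flanked by two quaternary carbons, is not expected to enolise. Fischer esterification (MeOH, cat. H2SO4, rt) esterifies only the unhindered side-chain acid and returns 16.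

Step 1. What may go wrong: insufficient enantioselectivity in the copper-catalysed addition, or C-protonation of the zinc enolate before O-triflation. Fallback (sets out from 1, comes back at 4): the quaternary centre is made racemic and then resolved. Me2CuLi (Et2O, −78 °C) adds to 1 and the lithium enolate is trapped with N-phenylbis(trifluoromethanesulfonimide) to give racemic methyl 1-methyl-3-(trifluoromethylsulfonyloxy)cyclohex-2-ene-1-carboxylate F7. Iron-catalysed coupling with MeMgBr as in step 2 gives racemic methyl 1,3-dimethylcyclohex-2-ene-1-carboxylate F8, and preparative chromatography on a chiral stationary phase (SFC) separates the (S)-enantiomer 4.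

Step 12. What may go wrong: enolisation of the hindered C8 ketone by the basic ylide, leading to epimerisation at C9 or incomplete olefination. Fallback (sets out from 17, comes back at 18): addition–elimination under non-enolising conditions. Me3SiCH2Li/CeCl3 (THF, −78 °C, excess to allow for the carboxylate) adds to the ketone to give the β-hydroxysilane F9 (mixture at C8, of no consequence), and acid-induced Peterson elimination (cat. H2SO4, THF, 0 °C → rt) gives 18.

## Further compounds

F1 | step 9 | methyl (R)-3-methyl-7-oxoheptanoate | O=CCCC[C@@H](C)CC(=O)OC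
F2 | step 9 | methyl (3R)-6-formyl-3-methyl-7-oxooctanoate (C6 undefined, enolised) | CC(=O)C(C=O)CC[C@@H](C)CC(=O)OC
F3 | step 9 | (S)-1,3-dimethylcyclohex-2-ene-1-carbonyl chloride | CC1=C[C@@](C)(C(=O)Cl)CCC1
F4 | step 9 | methyl (3R)-6-acetyl-7-{[(1S)-1,3-dimethylcyclohex-2-ene-1-carbonyl]oxy}-3-methylhept-6-enoate (E/Z mixture) | CC1=C[C@@](C)(C(=O)OC=C(CC[C@@H](C)CC(=O)OC)C(C)=O)CCC1
F5 | step 9 | cyclobutane photoadduct: C5–C6–C9–C10 four-membered ring cis-fused to ring A and to the C19(=O)–O–C6 γ-lactone, acetyl and side chain on C9 (C9 undefined) | CC(=O)C1(CC[C@@H](C)CC(=O)OC)[C@H]2OC(=O)[C@@]3(C)CCC[C@]1(C)[C@@H]23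
F6 | step 9 | enone diacid: 8-oxo-17-norlabd-6-ene-15,19-dioic acid, cis-fused, stereocentres arranged as in 16 | O=C1C=C[C@@H]2[C@@](C)(CCC[C@]2(C)C(=O)O)[C@@H]1CC[C@@H](C)CC(=O)O
F7 | step 1 | racemic methyl 1-methyl-3-(trifluoromethylsulfonyloxy)cyclohex-2-ene-1-carboxylate | COC(=O)C1(C)C=C(OS(=O)(=O)C(F)(F)F)CCC1
F8 | step 1 | racemic methyl 1,3-dimethylcyclohex-2-ene-1-carboxylate | CC1=CC(C)(C(=O)OC)CCC1
F9 | step 12 | β-hydroxysilane: 8-hydroxy-8-[(trimethylsilyl)methyl] derivative of 17 (C8 undefined) | C[Si](C)(C)CC1(O)CC[C@@H]2[C@@](C)(CCC[C@]2(C)C(=O)O)[C@@H]1CC[C@@H](C)CC(=O)OC
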